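## Analysis of the target

The target 22 is a biflavone ether. An apigenin unit (5,7-dihydroxy-2-(4-hydroxyphenyl)chromen-4-one) is joined through one oxygen at its C8 to C4' of a genkwanin unit (5-hydroxy-7-methoxy-2-arylchromen-4-one); in each unit ring A is the benzo ring, ring C the pyranone (O1, C2, C3, C4, C4a, C8a) and ring B the 2-aryl group. There is no stereocentre and the molecule is achiral, so every problem is one of regiochemistry and of telling seven ring oxygens apart. Four of them must end as free phenols, one as the C7 methyl ether of the genkwanin unit, and one as the diaryl ether, which sits on a carbon flanked by C8a and by the C7 hydroxyl of the apigenin unit. Sensitive features are the electron-rich phloroglucinol-type ring A of the apigenin unit (oxidation, C-alkylation), both pyranones (opened by hot hydroxide), and the 8-aryloxy-5,7-dihydroxychromone, which in hot protic acid can open and reclose to the 6-aryloxy isomer (Wessely–Moser rearrangement). The hard points are to place the ether at C8 and not at C6, to forge a diaryl ether at a doubly ortho-substituted carbon, and to free four phenols while one methyl ether stays. The strategy rests on the O1–C8a bond of the genkwanin unit: C8a lies on ring A ortho to the C4 carbonyl, so it can enter as the fluorine-bearing carbon of a 2-fluoro-4,6-dimethoxybenzoyl group and receive O1 from the enol oxygen of a 1,3-diketone built on the ring B methyl ketone. Ring C of the genkwanin unit is thus closed without a free phenol on its ring A, and ring B can carry the differentiated oxygenated ring of the other half through the key step.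

## Retrosynthetic reasoning

**22 from 21.** The last operation only releases phenols. In 21 the three hydroxyls of the apigenin unit are benzyl ethers and both ring A oxygens of the genkwanin unit are methyl ethers. Four O–alkyl bonds are cut: the three O–benzyl bonds and the O–methyl bond at C5 of the genkwanin unit, the only methyl ether chelated to a carbonyl. A boron Lewis acid used cold cleaves exactly these and leaves the C7 methyl ether, and the low temperature avoids isomerisation of the 8-aryloxy-5,7-dihydroxychromone.

**21 from 17 and 18, through 19 and 20.** Ring C of the apigenin unit is cut at O1–C2 and C2–C3. This is the Baker–Venkataraman disconnection: 17 supplies the ortho-hydroxyaryl methyl ketone, 18 the C2 carbonyl with ring B. The forward sequence is O-acylation to 19, acyl shift to diketone 20 and cyclodehydration. Because 17 has only one free hydroxyl, ring closure can only give the 8-aryloxy isomer.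

**17 from 15, and 15 from 14.** The C4–C4a bond of the apigenin unit is cut, an aryl–acetyl bond made by acylation ortho to the one free hydroxyl of 15. That hydroxyl is released from the MOM ether of 14. The MOM group is the marker for the oxygen that becomes O1, while the two benzyl ethers mark the future C5 and C7 hydroxyls.

**14 from 12 and 5, through 13 (key disconnection).** Ring C of the genkwanin unit is cut at C3–C4 and O1–C8a. C3–C4 is an enolate acylation of methyl ketone 12 by acid chloride 5; O1–C8a is an intramolecular displacement of fluorine by the diketone enol oxygen of 13. Cutting here makes the synthesis convergent at a simple ketone, supplies O1 from the ketone oxygen of 12, and avoids any free ortho-hydroxyl on the dimethoxy ring. The forward reaction must acylate at carbon and then close a six-membered ring on an electron-rich fluoroarene.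

**12 from 10 and 11.** The diaryl ether is cut at O–C4' of ring B. The para-acetyl group of 11 activates fluorine for substitution by the phenoxide of 10, and the acetyl group is the handle needed in the key step.

**10 from 6, through 7, 8 and 9.** The phenol oxygen of 10 replaces the formyl carbon of 8 (aryl migration in a peracid oxidation, then formate cleavage). The formyl group of 6 serves twice: it differentiates one ortho hydroxyl by hydrogen bonding, so that 7 has two benzyl ethers and one free hydroxyl for the MOM group, and it is then exchanged for the oxygen that becomes the ether bridge.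

**5 from 1, through 3 and 4.** The acyl carbon is attached to 1 by formylation para to a methoxy group and ortho to fluorine, then oxidised to acid 4 and converted into chloride 5.

## Alternatives that were turned down

**Alternative 1:** Ring A of the apigenin unit is assembled by a Danheiser benzannulation instead of being taken from a phloroglucinol. The disconnection cuts C4a–C8a and C5–C6 (and formally C8–C8a) and leads to racemic 4-(4-bromophenoxy)-3-ethoxycyclobut-2-en-1-one A2 and ethoxyacetylene A3. Forward, heating opens A2 to a vinylketene, A3 adds across the ketene in a [2+2] step, the new cyclobutenone opens to a dienylketene, and 6π closure with tautomerisation gives 2-(4-bromophenoxy)-3,5-diethoxyphenol A1.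
- For it: the only free hydroxyl of A1 is at the future C8a, next to the aryloxy carbon. On the question of which oxygen becomes O1 this is stronger than the chosen plan, since no MOM/benzyl differentiation, formyl placeholder or peracid oxidation is needed. The diaryl ether is also carried in from the start.
- Against it: ring A can be bought as 6, so making four of its carbons through A2 (several steps, with an α-aryloxy group that is not routine on cyclobutenones) is poor economy.
- The ethyl ethers of A1 cannot be removed at the end without attacking the C7 methyl ether of the genkwanin unit, so benzyloxy analogues of A2 and A3 would be needed.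
- C4a of A1 still carries hydrogen, so the acetylation of step 10 remains with the same ortho/para question.
- The bromide of A1 must still be turned into the whole genkwanin unit, starting with an acetyl group that 12 has from a commercial arene.
- Comparison: the benzannulation wins on the O1 problem; the chosen plan solves that problem in three simple steps (4 to 6), is shorter overall, and has a protecting-group pattern that fits the final unmasking.

**Alternative 2:** Ring B of the genkwanin unit is built de novo. The disconnection cuts C2'–C3' and C4'–C5' and leads to methyl coumalate A5 and the aryl ethynyl ether A6 (1,5-bis(benzyloxy)-2-(ethynyloxy)-3-(methoxymethoxy)benzene), which would come from 10 in two steps. Forward, the electron-rich alkyne adds across C3 and C6 of the electron-poor pyranone, the terminal alkyne carbon bonding to C6, and the bicyclic lactone loses CO2 to give methyl 4-[2,4-bis(benzyloxy)-6-(methoxymethoxy)phenoxy]benzoate A4.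
- For it: the para relationship follows from the polarity of the partners. No substitution at a fluoroarene by a hindered, easily oxidised phenoxide is needed, so on this point it is at least as strong as step 7.
- For it: the ester oxidation level of A4 would allow a classical Baker–Venkataraman closure with a purchasable ortho-hydroxyaryl ketone, which would save the three steps to 5.
- Against it: ring B is a plain para-disubstituted benzene that costs nothing as 11, so two steps to A6 plus a cycloaddition replace the single step 7.
- Aryl ynol ethers are thermally fragile, while pyranone cycloadditions with CO2 loss need prolonged heating.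
- A4 would have to be converted into a methyl ketone before it could enter step 8.
- Comparison: the chosen plan offers a one-step entry to 12 with the acetyl handle at the right oxidation level.

**Alternative 3:** Ring A of the apigenin unit is formed last on a preformed pyranone, in the manner of polyketide biosynthesis. The disconnection cuts C4a–C5 and leads to the racemic keto ester A8 (ethyl 4-[6-[4-(benzyloxy)phenyl]-4-oxo-4H-pyran-2-yl]-4-(4-bromophenoxy)-3-oxobutanoate). Forward, base removes the proton at the aryloxy-bearing carbon to give a dienolate extended through the pyranone. Its ring carbon next to the side chain (the future C4a) attacks the ester carbonyl in a Claisen closure, and enolisation gives 2-(4-benzyloxyphenyl)-8-(4-bromophenoxy)-5,7-dihydroxychromen-4-one A7.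
- For it: the aryloxy group is fixed at C8 by the connectivity of the chain, so neither the O1 differentiation nor the regiochemistry of step 10 arises. On that point it is stronger than the chosen plan, and ring C is already present.
- Against it: A8 has three acidic sites, and the most acidic one (the methylene between the two carbonyls) is not the one that must react, so a polyanion is needed.
- The α-aryloxy ketone can lose aryloxide, and 4-pyranones are opened by the strong bases required.
- The assembly of A8 is itself a multistep problem without a reliable route.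
- A7 arrives with two free phenols that must be protected again before the bromide can be elaborated.
- Comparison: the chosen plan places its one demanding operation, step 8, on a robust, fully protected substrate reached by short, familiar chemistry.

Key step: step 8

## Route

Assumption: 4-(benzyloxy)benzoyl chloride 18 is purchased as such.

Step 1
Reactants: 1 1-fluoro-3,5-dimethoxybenzene
Product: 3 2-fluoro-4,6-dimethoxybenzaldehyde, via aryliminium chloride 2 (not isolated)
Conditions: POCl3, DMF, 0 °C → 70 °C; then ice/H2O
Reagents that add atoms: N,N-dimethylformamide CN(C)C=O; water O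
Why: Vilsmeier–Haack formylation of an activated arene; the chloroiminium electrophile should enter para to one methoxy group and ortho to the other, beside the small fluorine, in preference to the crowded carbon between the two methoxy groups. Iminium salt 2 is hydrolysed on aqueous work-up, and any regioisomer should be removable at this crystalline stage.

Step 2
Reactants: 3 2-fluoro-4,6-dimethoxybenzaldehyde
Product: 4 2-fluoro-4,6-dimethoxybenzoic acid
Conditions: NaClO2, NaH2PO4, 2-methyl-2-butene, t-BuOH/THF/H2O, 0 °C → rt
Reagents that add atoms: sodium chlorite [Na+].[O-]Cl=O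
Why: Pinnick oxidation; chlorous acid oxidises the aldehyde without touching the aryl fluoride, and the alkene takes up the hypochlorous acid so that the electron-rich ring is not chlorinated.

Step 3
Reactants: 4 2-fluoro-4,6-dimethoxybenzoic acid
Product: 5 2-fluoro-4,6-dimethoxybenzoyl chloride
Conditions: (COCl)2, DMF (cat.), CH2Cl2, 0 °C → rt; evaporated and used crude
Reagents that add atoms: oxalyl chloride O=C(Cl)C(=O)Cl
Why: Acid chloride formation through the catalytic chloroiminium species; the by-products are gases, so crude 5 can be taken directly into step 8.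

Step 4
Reactants: 6 2,4,6-trihydroxybenzaldehyde
Product: 7 2,4-bis(benzyloxy)-6-hydroxybenzaldehyde
Conditions: BnBr (2.1 equiv), K2CO3, DMF, 0 °C → rt
Reagents that add atoms: benzyl bromide BrCc1ccccc1
Why: Williamson etherification under weak base; the para hydroxyl and one ortho hydroxyl are alkylated, while the remaining ortho hydroxyl is hydrogen-bonded to the formyl group and is the least acidic and least nucleophilic. This differentiates the oxygen that later becomes O1 of the apigenin unit.

Step 5
Reactants: 7 2,4-bis(benzyloxy)-6-hydroxybenzaldehyde
Product: 8 2,4-bis(benzyloxy)-6-(methoxymethoxy)benzaldehyde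
Conditions: MOMCl, i-Pr2NEt, CH2Cl2, 0 °C → 40 °C
Reagents that add atoms: chloromethyl methyl ether COCCl
Why: Acetal protection of the chelated phenol with excess chloride and an amine base; the MOM ether is stable to the peracid, carbonate and lithium amide steps ahead and can later be removed by dilute acid without loss of benzyl ethers.

Step 6
Reactants: 8 2,4-bis(benzyloxy)-6-(methoxymethoxy)benzaldehyde
Product: 10 2,4-bis(benzyloxy)-6-(methoxymethoxy)phenol, via aryl formate 9 (not isolated)
Conditions: mCPBA, CH2Cl2, 0 °C → rt; aq. NaHCO3 wash; then K2CO3 (cat.), MeOH, rt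
Reagents that add atoms: 3-chloroperoxybenzoic acid OOC(=O)c1cccc(Cl)c1
Why: Dakin-type Baeyer–Villiger oxidation; in the Criegee intermediate the electron-rich trialkoxyaryl group migrates in preference to hydrogen, giving formate 9, which is methanolysed without isolation. The formyl carbon is thereby replaced by the oxygen that becomes the ether bridge.

Step 7
Reactants: 10 2,4-bis(benzyloxy)-6-(methoxymethoxy)phenol; 11 4'-fluoroacetophenone
Product: 12 1-[4-[2,4-bis(benzyloxy)-6-(methoxymethoxy)phenoxy]phenyl]ethanone
Conditions: K2CO3, DMSO, 110 °C, argon
Reagents that add atoms: none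
Why: Nucleophilic aromatic substitution by addition–elimination; the para-acetyl group stabilises the Meisenheimer intermediate and fluorine is the leaving group. The electron-rich phenoxide is a strong nucleophile despite its two ortho substituents, and exclusion of air prevents its oxidation.

Step 8
Reactants: 12 1-[4-[2,4-bis(benzyloxy)-6-(methoxymethoxy)phenoxy]phenyl]ethanone; 5 2-fluoro-4,6-dimethoxybenzoyl chloride
Product: 14 2-[4-[2,4-bis(benzyloxy)-6-(methoxymethoxy)phenoxy]phenyl]-5,7-dimethoxychromen-4-one, via fluoroaryl 1,3-diketone 13 (not isolated)
Conditions: LiN(SiMe3)2 (2.5 equiv), THF, −78 °C; 5, −78 → 0 °C; aq. NH4Cl; solvent exchange; then K2CO3, DMF, 90 °C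
Reagents that add atoms: none
Why: Crossed Claisen-type C-acylation followed by intramolecular nucleophilic aromatic substitution. LiN(SiMe3)2 converts methyl ketone 12 into its lithium enolate, which attacks acid chloride 5 at carbon to form C3–C4; diketone 13 is at once deprotonated by the excess base, which makes the C-acylation irreversible and blocks a second acylation. On heating with K2CO3 in DMF the diketone enolate oxygen on the ring B side adds to the fluorine-bearing carbon ortho to the aroyl carbonyl, and the Meisenheimer intermediate, stabilised by that carbonyl, loses fluoride to form O1–C8a. Ring C closes as a six-membered ring by addition–elimination at a trigonal carbon (formally 6-endo-trig, since the C4a=C8a bond that takes up the charge lies inside the new ring); the other diketone oxygen could only form a four-membered ring, so there is no regiochemical choice. The closest known reaction type is the one-flask chromone and 4-quinolone synthesis from ketone enolates and 2-halobenzoyl chlorides. No stereocentre is formed. The selectivity needed is C- over O-acylation, secured by the lithium counter-ion in THF at low temperature with excess base; the substitution should not be retarded by resonance from the two methoxy groups, because both are meta to the attacked carbon while the activating carbonyl is ortho. The MOM ether, the benzyl ethers and the diaryl ether of 12 are inert to both stages.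

Step 9
Reactants: 14 2-[4-[2,4-bis(benzyloxy)-6-(methoxymethoxy)phenoxy]phenyl]-5,7-dimethoxychromen-4-one
Product: 15 2-[4-[2,4-bis(benzyloxy)-6-hydroxyphenoxy]phenyl]-5,7-dimethoxychromen-4-one
Conditions: 3 M HCl, MeOH/THF, 50 °C
Reagents that add atoms: none
Why: Acid-catalysed acetal cleavage through the oxocarbenium ion, which methanol intercepts as dimethoxymethane so that no formaldehyde attacks the electron-rich ring. Benzyl and methyl ethers, the diaryl ether and the chromone are stable to dilute acid at this temperature.

Step 10
Reactants: 15 2-[4-[2,4-bis(benzyloxy)-6-hydroxyphenoxy]phenyl]-5,7-dimethoxychromen-4-one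
Product: 17 2-[4-[3-acetyl-4,6-bis(benzyloxy)-2-hydroxyphenoxy]phenyl]-5,7-dimethoxychromen-4-one, via difluoroboron chelate 16 (not isolated)
Conditions: Ac2O (1.5 equiv), BF3·OEt2, CH2Cl2, 0 → 40 °C; then NaOAc, MeOH/H2O, 60 °C
Reagents that add atoms: acetic anhydride CC(=O)OC(C)=O
Why: Friedel–Crafts acylation of a phenol (Fries-type ortho-acylation with BF3); the only free ortho position is the carbon between the hydroxyl and a benzyloxy group, and acylation there is driven by the six-membered difluoroboron chelate 16, which cannot form after attack para to the hydroxyl. The chelate ties up the new carbonyl and so shields the neighbouring benzyl ether, BF3 coordination deactivates the dimethoxychromone ring, and mild hydrolysis releases 17.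

Step 11
Reactants: 17 2-[4-[3-acetyl-4,6-bis(benzyloxy)-2-hydroxyphenoxy]phenyl]-5,7-dimethoxychromen-4-one; 18 4-(benzyloxy)benzoyl chloride
Product: 19 2-acetyl-3,5-bis(benzyloxy)-6-[4-(5,7-dimethoxy-4-oxochromen-2-yl)phenoxy]phenyl 4-(benzyloxy)benzoate
Conditions: pyridine, DMAP (cat.), CH2Cl2, rt → 40 °C
Reagents that add atoms: none
Why: O-acylation of the chelated phenol by acylpyridinium transfer, the first stage of the Baker–Venkataraman sequence; DMAP and gentle warming overcome the hindrance from the flanking aryloxy and acetyl groups.

Step 12
Reactants: 19 2-acetyl-3,5-bis(benzyloxy)-6-[4-(5,7-dimethoxy-4-oxochromen-2-yl)phenoxy]phenyl 4-(benzyloxy)benzoate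
Product: 21 5,7-bis(benzyloxy)-2-[4-(benzyloxy)phenyl]-8-[4-(5,7-dimethoxy-4-oxochromen-2-yl)phenoxy]chromen-4-one, via 1,3-diketone 20 (not isolated)
Conditions: LiN(SiMe3)2, THF, −20 °C → rt; AcOH; then p-TsOH·H2O (cat.), toluene, 90 °C
Reagents that add atoms: none
Why: Baker–Venkataraman rearrangement; the acetyl enolate attacks the neighbouring ester carbonyl in an intramolecular Claisen condensation to give diketone 20, and acid-catalysed cyclodehydration then closes ring C of the apigenin unit through the only free phenol, which fixes the ether at C8. A non-nucleophilic amide base is used so that the existing chromone is not opened, and the acid is mild enough for the benzyl ethers.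

Step 13
Reactants: 21 5,7-bis(benzyloxy)-2-[4-(benzyloxy)phenyl]-8-[4-(5,7-dimethoxy-4-oxochromen-2-yl)phenoxy]chromen-4-one
Product: 22 5,7-dihydroxy-8-[4-(5-hydroxy-7-methoxy-4-oxochromen-2-yl)phenoxy]-2-(4-hydroxyphenyl)chromen-4-one
Conditions: BCl3 (excess), pentamethylbenzene, CH2Cl2, −78 → 0 °C; then H2O
Reagents that add atoms: none
Why: Lewis-acid ether cleavage; the aryl benzyl ethers are cleaved cold with pentamethylbenzene trapping the benzyl cation, and the C5 methyl ether of the genkwanin unit is cleaved through its six-membered boron chelate with the C4 carbonyl, whereas the unchelated C7 methyl ether should survive at or below 0 °C. The low temperature and the absence of hot protic acid avoid Wessely–Moser isomerisation.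

## Compound list

1 | 1-fluoro-3,5-dimethoxybenzene | COc1cc(F)cc(OC)c1 | starting material
2 | N-[(2-fluoro-4,6-dimethoxyphenyl)methylidene]-N-methylmethanaminium chloride | C[N+](C)=Cc1c(F)cc(OC)cc1OC.[Cl-] | intermediate
3 | 2-fluoro-4,6-dimethoxybenzaldehyde | COc1cc(F)c(C=O)c(OC)c1 | intermediate
4 | 2-fluoro-4,6-dimethoxybenzoic acid | COc1cc(F)c(C(=O)O)c(OC)c1 | intermediate
5 | 2-fluoro-4,6-dimethoxybenzoyl chloride | COc1cc(F)c(C(Cl)=O)c(OC)c1 | intermediate
6 | 2,4,6-trihydroxybenzaldehyde | O=Cc1c(O)cc(O)cc1O | starting material
7 | 2,4-bis(benzyloxy)-6-hydroxybenzaldehyde | O=Cc1c(O)cc(OCc2ccccc2)cc1OCc1ccccc1 | intermediate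
8 | 2,4-bis(benzyloxy)-6-(methoxymethoxy)benzaldehyde | COCOc1cc(OCc2ccccc2)cc(OCc2ccccc2)c1C=O | intermediate
9 | 2,4-bis(benzyloxy)-6-(methoxymethoxy)phenyl formate | COCOc1cc(OCc2ccccc2)cc(OCc2ccccc2)c1OC=O | intermediate
10 | 2,4-bis(benzyloxy)-6-(methoxymethoxy)phenol | COCOc1cc(OCc2ccccc2)cc(OCc2ccccc2)c1O | intermediate
11 | 4'-fluoroacetophenone (1-(4-fluorophenyl)ethanone) | CC(=O)c1ccc(F)cc1 | starting material
12 | 1-[4-[2,4-bis(benzyloxy)-6-(methoxymethoxy)phenoxy]phenyl]ethanone | CC(=O)c1ccc(Oc2c(OCOC)cc(OCc3ccccc3)cc2OCc2ccccc2)cc1 | intermediate
13 | 1-[4-[2,4-bis(benzyloxy)-6-(methoxymethoxy)phenoxy]phenyl]-3-(2-fluoro-4,6-dimethoxyphenyl)propane-1,3-dione | COCOc1cc(OCc2ccccc2)cc(OCc2ccccc2)c1Oc1ccc(C(=O)CC(=O)c2c(F)cc(OC)cc2OC)cc1 | intermediate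
14 | 2-[4-[2,4-bis(benzyloxy)-6-(methoxymethoxy)phenoxy]phenyl]-5,7-dimethoxychromen-4-one | COc1cc(OC)c2c(=O)cc(-c3ccc(Oc4c(OCOC)cc(OCc5ccccc5)cc4OCc4ccccc4)cc3)oc2c1 | intermediate
15 | 2-[4-[2,4-bis(benzyloxy)-6-hydroxyphenoxy]phenyl]-5,7-dimethoxychromen-4-one | COc1cc(OC)c2c(=O)cc(-c3ccc(Oc4c(O)cc(OCc5ccccc5)cc4OCc4ccccc4)cc3)oc2c1 | intermediate
16 | difluoroboron O,O-chelate of 17 (boron bridging the phenol oxygen and the acetyl oxygen) | CC1=[O+][B-](F)(F)Oc2c1c(OCc3ccccc3)cc(OCc3ccccc3)c2Oc2ccc(-c3cc(=O)c4c(OC)cc(OC)cc4o3)cc2 | intermediate
17 | 2-[4-[3-acetyl-4,6-bis(benzyloxy)-2-hydroxyphenoxy]phenyl]-5,7-dimethoxychromen-4-one | COc1cc(OC)c2c(=O)cc(-c3ccc(Oc4c(O)c(C(C)=O)c(OCc5ccccc5)cc4OCc4ccccc4)cc3)oc2c1 | intermediate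
18 | 4-(benzyloxy)benzoyl chloride | O=C(Cl)c1ccc(OCc2ccccc2)cc1 | starting material
19 | 2-acetyl-3,5-bis(benzyloxy)-6-[4-(5,7-dimethoxy-4-oxochromen-2-yl)phenoxy]phenyl 4-(benzyloxy)benzoate | COc1cc(OC)c2c(=O)cc(-c3ccc(Oc4c(OC(=O)c5ccc(OCc6ccccc6)cc5)c(C(C)=O)c(OCc5ccccc5)cc4OCc4ccccc4)cc3)oc2c1 | intermediate
20 | 1-[4,6-bis(benzyloxy)-3-[4-(5,7-dimethoxy-4-oxochromen-2-yl)phenoxy]-2-hydroxyphenyl]-3-[4-(benzyloxy)phenyl]propane-1,3-dione | COc1cc(OC)c2c(=O)cc(-c3ccc(Oc4c(O)c(C(=O)CC(=O)c5ccc(OCc6ccccc6)cc5)c(OCc5ccccc5)cc4OCc4ccccc4)cc3)oc2c1 | intermediate
21 | 5,7-bis(benzyloxy)-2-[4-(benzyloxy)phenyl]-8-[4-(5,7-dimethoxy-4-oxochromen-2-yl)phenoxy]chromen-4-one | O=c1cc(-c2ccc(OCc3ccccc3)cc2)oc2c(Oc3ccc(-c4cc(=O)c5c(OC)cc(OC)cc5o4)cc3)c(OCc3ccccc3)cc(OCc3ccccc3)c12 | intermediate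
22 | 5,7-dihydroxy-8-[4-(5-hydroxy-7-methoxy-4-oxochromen-2-yl)phenoxy]-2-(4-hydroxyphenyl)chromen-4-one | COc1cc(O)c2c(=O)cc(-c3ccc(Oc4c(O)cc(O)c5c(=O)cc(-c6ccc(O)cc6)oc45)cc3)oc2c1 | target

## Step count and risk

Total step count: 13. Longest linear sequence: 10 steps (6 to 22, steps 4 to 13); the branch from 1 adds 3 steps before it joins at step 8.

**Step 8 (key step).** The enolate may be acylated at oxygen or twice, or the amide base may consume the hindered acid chloride. The fluoride displacement may also be slow, because the 2,6-disubstituted, electron-rich aroyl group is twisted out of conjugation with its carbonyl, and retro-Claisen cleavage of the diketone could then compete on long heating. Fallback, from 10 back to the route at 15: the roles of the two halves are reversed and ring C is closed by a Baker–Venkataraman sequence. Phenol 10 is arylated with 4-fluorobenzonitrile (K2CO3, DMSO, 100 °C) to give 4-[2,4-bis(benzyloxy)-6-(methoxymethoxy)phenoxy]benzonitrile F1. Hydrolysis with KOH in aqueous ethanol at reflux gives 4-[2,4-bis(benzyloxy)-6-(methoxymethoxy)phenoxy]benzoic acid F2. Carbodiimide coupling (EDC·HCl, DMAP, CH2Cl2) with purchased 1-(2-hydroxy-4,6-dimethoxyphenyl)ethanone gives 2-acetyl-3,5-dimethoxyphenyl 4-[2,4-bis(benzyloxy)-6-(methoxymethoxy)phenoxy]benzoate F3. Acyl shift with KOt-Bu in THF gives 1-[4-[2,4-bis(benzyloxy)-6-(methoxymethoxy)phenoxy]phenyl]-3-(2-hydroxy-4,6-dimethoxyphenyl)propane-1,3-dione F4. Warming F4 with HCl in MeOH/THF should cyclodehydrate it and remove the MOM group in the same operation, giving 15.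

**Step 10.** Acylation may occur para to the hydroxyl, at the carbon between the two benzyloxy groups. The Lewis acid may also cause loss or migration of benzyl groups, or further acetylation of the new methyl ketone. Fallback, from 15 back to 17: the carbon is introduced by a reaction that is ortho-specific through the magnesium phenoxide. Formylation with MgCl2, Et3N and paraformaldehyde in MeCN at reflux should give 2-[4-[4,6-bis(benzyloxy)-3-formyl-2-hydroxyphenoxy]phenyl]-5,7-dimethoxychromen-4-one F5. MeMgBr (2.5 equiv, THF, −78 °C) should add to the aldehyde faster than to the vinylogous-ester carbonyl of the chromone, giving racemic 2-[4-[4,6-bis(benzyloxy)-2-hydroxy-3-(1-hydroxyethyl)phenoxy]phenyl]-5,7-dimethoxychromen-4-one F6. Oxidation of the benzylic alcohol with MnO2 in CH2Cl2 gives 17.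

**Step 13.** Cleavage of the chelated methyl ether may be incomplete at the temperature that protects the C7 methyl ether, or demethylation may go too far on warming. Benzyl cations may also alkylate the freed phloroglucinol ring. Fallback, from 21 back to 22: the deprotection is split into two orthogonal stages. Hydrogenolysis (H2, Pd/C, THF/MeOH, rt) removes the three benzyl groups and gives 8-[4-(5,7-dimethoxy-4-oxochromen-2-yl)phenoxy]-5,7-dihydroxy-2-(4-hydroxyphenyl)chromen-4-one F7. Chelation-controlled mono-demethylation of F7 with AlCl3 in MeCN at 50 °C then gives 22.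

**Step 7.** The electron-rich phenoxide may be oxidised at the temperature required, the attack may be slow because of the two ortho substituents, and the methyl ketone may self-condense under carbonate. Fallback, from 10 back to 12: the ether is made by copper catalysis instead of addition–elimination. Phenol 10 and 4'-iodoacetophenone are coupled with CuI, picolinic acid and K3PO4 in DMSO at 85 °C, an Ullmann-type method suited to hindered phenols; no new intermediate is made.

**Step 4.** The alkylation may give a statistical mixture of under- and over-benzylated material, and the phloroglucinol nucleus may be benzylated at carbon. Fallback, from 6 back to 7: all three hydroxyls are benzylated (excess BnBr, K2CO3, DMF, 60 °C) to give 2,4,6-tris(benzyloxy)benzaldehyde F8. One of the two equivalent ortho benzyl groups is then removed by chelation-controlled cleavage with MgBr2·OEt2 in toluene/Et2O at 60 °C. This should stop at 7, because the hydrogen-bonded hydroxyaldehyde formed is deactivated towards a second cleavage.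

## Further compounds

F1 | step 8 | 4-[2,4-bis(benzyloxy)-6-(methoxymethoxy)phenoxy]benzonitrile | N#Cc1ccc(Oc2c(OCOC)cc(OCc3ccccc3)cc2OCc2ccccc2)cc1
F2 | step 8 | 4-[2,4-bis(benzyloxy)-6-(methoxymethoxy)phenoxy]benzoic acid | OC(=O)c1ccc(Oc2c(OCOC)cc(OCc3ccccc3)cc2OCc2ccccc2)cc1
F3 | step 8 | 2-acetyl-3,5-dimethoxyphenyl 4-[2,4-bis(benzyloxy)-6-(methoxymethoxy)phenoxy]benzoate | CC(=O)c1c(OC)cc(OC)cc1OC(=O)c1ccc(Oc2c(OCOC)cc(OCc3ccccc3)cc2OCc2ccccc2)cc1
F4 | step 8 | 1-[4-[2,4-bis(benzyloxy)-6-(methoxymethoxy)phenoxy]phenyl]-3-(2-hydroxy-4,6-dimethoxyphenyl)propane-1,3-dione | COCOc1cc(OCc2ccccc2)cc(OCc2ccccc2)c1Oc1ccc(C(=O)CC(=O)c2c(O)cc(OC)cc2OC)cc1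
F5 | step 10 | 2-[4-[4,6-bis(benzyloxy)-3-formyl-2-hydroxyphenoxy]phenyl]-5,7-dimethoxychromen-4-one | COc1cc(OC)c2c(=O)cc(-c3ccc(Oc4c(O)c(C=O)c(OCc5ccccc5)cc4OCc4ccccc4)cc3)oc2c1
F6 | step 10 | racemic 2-[4-[4,6-bis(benzyloxy)-2-hydroxy-3-(1-hydroxyethyl)phenoxy]phenyl]-5,7-dimethoxychromen-4-one | COc1cc(OC)c2c(=O)cc(-c3ccc(Oc4c(O)c(C(C)O)c(OCc5ccccc5)cc4OCc4ccccc4)cc3)oc2c1
F7 | step 13 | 8-[4-(5,7-dimethoxy-4-oxochromen-2-yl)phenoxy]-5,7-dihydroxy-2-(4-hydroxyphenyl)chromen-4-one | COc1cc(OC)c2c(=O)cc(-c3ccc(Oc4c(O)cc(O)c5c(=O)cc(-c6ccc(O)cc6)oc45)cc3)oc2c1
F0 | step 7 | none | none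
F8 | step 4 | 2,4,6-tris(benzyloxy)benzaldehyde | O=Cc1c(OCc2ccccc2)cc(OCc2ccccc2)cc1OCc1ccccc1
A1 | alternative 1 | 2-(4-bromophenoxy)-3,5-diethoxyphenol | Oc1cc(OCC)cc(OCC)c1Oc1ccc(Br)cc1
A2 | alternative 1 | racemic 4-(4-bromophenoxy)-3-ethoxycyclobut-2-en-1-one | CCOC1=CC(=O)C1Oc1ccc(Br)cc1
A3 | alternative 1 | ethoxyacetylene | C#COCC
A4 | alternative 2 | methyl 4-[2,4-bis(benzyloxy)-6-(methoxymethoxy)phenoxy]benzoate | COC(=O)c1ccc(Oc2c(OCOC)cc(OCc3ccccc3)cc2OCc2ccccc2)cc1
A5 | alternative 2 | methyl coumalate (methyl 2-oxo-2H-pyran-5-carboxylate) | COC(=O)C1=COC(=O)C=C1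
A6 | alternative 2 | 1,5-bis(benzyloxy)-2-(ethynyloxy)-3-(methoxymethoxy)benzene | C#COc1c(OCOC)cc(OCc2ccccc2)cc1OCc1ccccc1
A7 | alternative 3 | 2-(4-benzyloxyphenyl)-8-(4-bromophenoxy)-5,7-dihydroxychromen-4-one | O=c1cc(-c2ccc(OCc3ccccc3)cc2)oc2c(Oc3ccc(Br)cc3)c(O)cc(O)c12
A8 | alternative 3 | racemic ethyl 4-[6-[4-(benzyloxy)phenyl]-4-oxo-4H-pyran-2-yl]-4-(4-bromophenoxy)-3-oxobutanoate | CCOC(=O)CC(=O)C(Oc1ccc(Br)cc1)c1cc(=O)cc(-c2ccc(OCc3ccccc3)cc2)o1
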